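**Retrosynthetic overview**
1. The Cα=Cβ bond of the trienone is cut by Claisen–Schmidt condensation. This gives an aryl methyl ketone that already carries the side chain, plus ethyl (2E,4E)-6-oxohexa-2,4-dienoate. Both ethyl esters are saponified in the same flask.
2. In the heptenoic side chain, C2=C3 comes from a Wittig reaction and C3–C4 from linear hydroformylation of an (R)-3-arylbut-1-ene, both in one pot.
3. The aryl–C6 bond and the only stereocentre come from a chiral Brønsted-acid-catalysed enantioselective aromatic Claisen rearrangement of the achiral (E)-crotyl ether of 2'-hydroxy-5'-methoxyacetophenone.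
4. The dienal ester comes from a Wittig reaction of ethyl (E)-4-oxobut-2-enoate with formylmethylene(triphenyl)phosphorane.
5. No ring is formed. The benzene ring is bought with three of its four substituents in place.

Assumption 1: bought (E)-but-2-en-1-ol is taken as E:Z ≥ 19:1, and the crotyl ether made from it is freed from the Z isomer on AgNO3-impregnated silica before the key step.
Assumption 2: the sense of induction of the new catalyst–substrate pair cannot be predicted safely. The first run shows which catalyst enantiomer gives the (R) product.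

**Step 1**
Reactants: 1 1-(2-hydroxy-5-methoxyphenyl)ethan-1-one (2'-hydroxy-5'-methoxyacetophenone); 2 (E)-but-2-en-1-ol
Product: 3 1-{2-[(2E)-but-2-en-1-yloxy]-5-methoxyphenyl}ethan-1-one
Conditions: PPh3 (1.2 equiv), DIAD (1.2 equiv), THF, 0 °C to rt, 6 h; chromatography on AgNO3-impregnated silica
Reagents that add atoms: none
Why: Mitsunobu etherification, in which the acidic phenol attacks the primary oxyphosphonium salt of 2 by SN2, so the E geometry is carried over unchanged and no stereocentre is made.

**Step 2**
Reactants: 3 1-{2-[(2E)-but-2-en-1-yloxy]-5-methoxyphenyl}ethan-1-one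
Product: 5 1-{3-[(2R)-but-3-en-2-yl]-2-hydroxy-5-methoxyphenyl}ethan-1-one, via ortho-dienone 4 (not isolated)
Conditions: IDPi (imidodiphosphorimidate acid from two 3,3'-bis[3,5-bis(trifluoromethyl)phenyl]-BINOL units of the same hand, both P=N groups carrying SO2CF3) 5 mol %, used as whichever enantiomer delivers (R)-5; cyclohexane/CHCl3 4:1 (0.1 M), 5 Å MS, 40 °C, 48 h
Reagents that add atoms: none
Why: Proposed new method: a metal-free, Brønsted-acid-catalysed enantioselective aromatic Claisen rearrangement of a simple aryl crotyl ether, in which the proton of the confined IDPi sits in the chelating pocket formed by the ether oxygen and the ortho-acetyl oxygen of 3 and polarises the O–CH2 bond into a charge-accelerated [3,3] shift (the effect by which CF3CO2H or BCl3 bring aromatic Claisen reactions from 180 °C to room temperature), the developing 2-acyl dienone 4 is a much better hydrogen-bond acceptor than the ether so the transition state is bound more tightly than the substrate, only one ortho position is free so the regiochemistry is fixed, the E-crotyl group reacts through a chair in which the chiral anion leaves only the Re face of crotyl C3 open to the ring carbon and thereby sets the (R) benzylic centre, and enolisation gives phenol 5 whose internal O–H···O=C bond makes it a poor ligand so the acid is released; the closest known reaction types are the guanidinium (hydrogen-bond-donor) catalysed enantioselective Claisen rearrangement of ester-substituted allyl vinyl ethers and the aromatic Claisen rearrangement of ester-bearing allyl naphthyl ethers catalysed by chiral divalent copper or cobalt Lewis acids.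

**Step 3**
Reactants: 5 1-{3-[(2R)-but-3-en-2-yl]-2-hydroxy-5-methoxyphenyl}ethan-1-one; 6 ethyl (triphenyl-λ5-phosphanylidene)acetate
Product: 8 ethyl (2E,6R)-6-(3-acetyl-2-hydroxy-5-methoxyphenyl)hept-2-enoate, via pentanal 7 (not isolated)
Conditions: Rh(acac)(CO)2 (1 mol %), Xantphos (3 mol %), CO/H2 1:1 (10 bar), toluene, 60 °C, 16 h; vent; then 6 (1.2 equiv), rt, 12 h
Reagents that add atoms: carbon monoxide, [C-]#[O+]
Why: Linear-selective hydroformylation followed by Wittig olefination in one pot, where the wide-bite-angle diphosphine puts rhodium on the unhindered terminal carbon of the α-branched alkene so aldehyde 7 forms without touching the benzylic centre, and the stabilised ylide reacts only with the aldehyde (not the hydrogen-bonded aryl ketone) to give the E-enoate.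

**Step 4**
Reactants: 9 ethyl (E)-4-oxobut-2-enoate; 10 (triphenyl-λ5-phosphanylidene)acetaldehyde
Product: 11 ethyl (2E,4E)-6-oxohexa-2,4-dienoate
Conditions: 10 (1.0 equiv, added slowly), toluene, rt, 16 h
Reagents that add atoms: none
Why: Wittig olefination with a formyl-stabilised ylide, which is E-selective, and 9 is more electrophilic than the vinylogous product 11 so a second homologation stays minor.

**Step 5**
Reactants: 8 ethyl (2E,6R)-6-(3-acetyl-2-hydroxy-5-methoxyphenyl)hept-2-enoate; 11 ethyl (2E,4E)-6-oxohexa-2,4-dienoate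
Product: 15 (2E,4E,6E)-8-{3-[(2R,5E)-6-carboxyhex-5-en-2-yl]-2-hydroxy-5-methoxyphenyl}-8-oxoocta-2,4,6-trienoic acid (CNP0274934.1), via keto acid 12 (not isolated), via aldehyde acid 13 (not isolated), via aldol adduct 14 (not isolated)
Conditions: 8, 50 % aq KOH (15 equiv), EtOH, 0 °C to rt, 1 h; then 11 (1.3 equiv) in EtOH over 1 h at 0 °C, rt, 16 h; ice, 2 M HCl to pH 2
Reagents that add atoms: potassium hydroxide, [K+].[OH-]
Why: Claisen–Schmidt aldol condensation with concurrent saponification, in which fast ester hydrolysis turns both enoates into carboxylates that resist oxa-Michael addition and deconjugation, the methyl ketone enolate adds to the non-enolisable aldehyde and E1cB loss of water gives the E alkene, the phenolate form keeps the chain open rather than closed to a chromanone, and the non-acidic benzylic centre is untouched.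

**Compound list**
1 | 1-(2-hydroxy-5-methoxyphenyl)ethan-1-one | CC(=O)c1cc(OC)ccc1O | starting material
2 | (E)-but-2-en-1-ol | C/C=C/CO | starting material
3 | 1-{2-[(2E)-but-2-en-1-yloxy]-5-methoxyphenyl}ethan-1-one | CC(=O)c1cc(OC)ccc1OC/C=C/C | intermediate
4 | (6R)-2-acetyl-6-[(2R)-but-3-en-2-yl]-4-methoxycyclohexa-2,4-dien-1-one (chair product, not isolated) | CC(=O)C1=CC(OC)=C[C@@H]([C@H](C)C=C)C1=O | intermediate
5 | 1-{3-[(2R)-but-3-en-2-yl]-2-hydroxy-5-methoxyphenyl}ethan-1-one | CC(=O)c1cc(OC)cc([C@H](C)C=C)c1O | intermediate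
6 | ethyl (triphenyl-λ5-phosphanylidene)acetate | CCOC(=O)C=P(c1ccccc1)(c1ccccc1)c1ccccc1 | starting material
7 | (4R)-4-(3-acetyl-2-hydroxy-5-methoxyphenyl)pentanal (not isolated) | CC(=O)c1cc(OC)cc([C@H](C)CCC=O)c1O | intermediate
8 | ethyl (2E,6R)-6-(3-acetyl-2-hydroxy-5-methoxyphenyl)hept-2-enoate | CC(=O)c1cc(OC)cc([C@H](C)CC/C=C/C(=O)OCC)c1O | intermediate
9 | ethyl (E)-4-oxobut-2-enoate | CCOC(=O)/C=C/C=O | starting material
10 | (triphenyl-λ5-phosphanylidene)acetaldehyde | O=CC=P(c1ccccc1)(c1ccccc1)c1ccccc1 | starting material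
11 | ethyl (2E,4E)-6-oxohexa-2,4-dienoate | CCOC(=O)/C=C/C=C/C=O | intermediate
12 | (2E,6R)-6-(3-acetyl-2-hydroxy-5-methoxyphenyl)hept-2-enoic acid (present as potassium salt, not isolated) | CC(=O)c1cc(OC)cc([C@H](C)CC/C=C/C(=O)O)c1O | intermediate
13 | (2E,4E)-6-oxohexa-2,4-dienoic acid (present as potassium salt, not isolated) | O=C/C=C/C=C/C(=O)O | intermediate
14 | (2E,4E)-8-{3-[(2R,5E)-6-carboxyhex-5-en-2-yl]-2-hydroxy-5-methoxyphenyl}-6-hydroxy-8-oxoocta-2,4-dienoic acid (both C6 epimers, not isolated) | OC(=O)/C=C/C=C/C(O)CC(=O)c1cc(OC)cc([C@H](C)CC/C=C/C(=O)O)c1O | intermediate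
15 | (2E,4E,6E)-8-{3-[(2R,5E)-6-carboxyhex-5-en-2-yl]-2-hydroxy-5-methoxyphenyl}-8-oxoocta-2,4,6-trienoic acid | COc1cc(C(=O)/C=C/C=C/C=C/C(=O)O)c(O)c([C@H](C)CC/C=C/C(=O)O)c1 | target

**Total step count:** 5. **Longest linear sequence:** 4 (steps 1, 2, 3, 5).

**Three steps most likely to fail**

**Step 2 (the proposed new step).**
- The acid may not lower the barrier enough at 40 °C.
- It may ionise the ether to a crotyl cation, giving the linear [1,3] product and low ee.
- It may cyclise 5 to a 2,3-dimethyldihydrobenzofuran.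

The fallback uses known chemistry. It sets out from 1 and comes back at 5. Bought, achiral (E)-pent-3-en-2-one is reduced with catecholborane and 10 mol % (S)-Me-CBS oxazaborolidine (toluene, −78 °C) to (2R,3E)-pent-3-en-2-ol F1. Mitsunobu coupling of F1 with 1 (PPh3, DIAD, THF, 0 °C) goes with inversion to 1-{5-methoxy-2-[(2S,3E)-pent-3-en-2-yloxy]phenyl}ethan-1-one F2. Thermal aromatic Claisen rearrangement (N,N-diethylaniline, 180 °C) transfers the C–O chirality through a chair to carbon and gives 1-{2-hydroxy-5-methoxy-3-[(2R,3E)-pent-3-en-2-yl]phenyl}ethan-1-one F3. Its minor Z isomer has the opposite configuration and is removed on AgNO3-impregnated silica. Ethenolysis (ethylene 5 bar, second-generation Hoveyda–Grubbs catalyst, toluene, 40 °C) trims the propenyl group to vinyl and gives 5.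

**Step 5.**
- The acceptor-substituted dienal may be consumed by Michael addition or decay in strong base.
- The product may close to a 2-dienylchromanone on work-up.

The fallback replaces the aldol condensation by a neutral Wittig olefination. It sets out from 8 and comes back at 15. CuBr2 (2.1 equiv, EtOAc/CHCl3, reflux) gives ethyl (2E,6R)-6-[3-(bromoacetyl)-2-hydroxy-5-methoxyphenyl]hept-2-enoate F6. PPh3 (toluene, rt) gives the phenacyl(triphenyl)phosphonium bromide F7. Brief shaking with aq Na2CO3/CH2Cl2 gives the keto-stabilised ylide F8. Reaction of F8 with 11 (CH2Cl2, 40 °C) gives the diethyl ester of the target F9. LiOH (THF/H2O, 0 °C to rt, then dilute HCl) gives 15.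

**Step 3.**
- Rhodium hydride may isomerise the alkene to the trisubstituted styrene, which costs material and possibly ee.
- The o-hydroxyaryl ketone may bind rhodium.
- The branched aldehyde may form.

The fallback replaces carbonylation by B-alkyl cross-coupling. It sets out from 5 and comes back at 8. 9-BBN (3.3 equiv, THF, 0 °C to rt) hydroborates the vinyl terminus. It also borylates the phenol and reduces the ketone, giving the tris(9-BBN) adduct F4. Without isolation, aq K3PO4, PdCl2(dppf) (5 mol %) and bought ethyl (E)-3-iodoacrylate (DMF/THF, rt) give, after aqueous work-up, ethyl (2E,6R)-6-[2-hydroxy-3-(1-hydroxyethyl)-5-methoxyphenyl]hept-2-enoate F5 as carbinol epimers. MnO2 (CH2Cl2, rt) re-oxidises the benzylic alcohol to 8.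

**Further compounds**
F1 | step 2 | (2R,3E)-pent-3-en-2-ol | C[C@@H](O)/C=C/C
F2 | step 2 | 1-{5-methoxy-2-[(2S,3E)-pent-3-en-2-yloxy]phenyl}ethan-1-one | CC(=O)c1cc(OC)ccc1O[C@@H](C)/C=C/C
F3 | step 2 | 1-{2-hydroxy-5-methoxy-3-[(2R,3E)-pent-3-en-2-yl]phenyl}ethan-1-one | CC(=O)c1cc(OC)cc([C@H](C)/C=C/C)c1O
F4 | step 3 | tris(9-BBN) adduct of 5 (aryl borinate, carbinol borinate and primary B-alkyl group; carbinol epimers) | CC(OB1C2CCCC1CCC2)c1cc(OC)cc([C@H](C)CCB2C3CCCC2CCC3)c1OB1C2CCCC1CCC2
F5 | step 3 | ethyl (2E,6R)-6-[2-hydroxy-3-(1-hydroxyethyl)-5-methoxyphenyl]hept-2-enoate (carbinol epimers) | CC(O)c1cc(OC)cc([C@H](C)CC/C=C/C(=O)OCC)c1O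
F6 | step 5 | ethyl (2E,6R)-6-[3-(bromoacetyl)-2-hydroxy-5-methoxyphenyl]hept-2-enoate | O=C(CBr)c1cc(OC)cc([C@H](C)CC/C=C/C(=O)OCC)c1O
F7 | step 5 | (2-{3-[(2R,5E)-7-ethoxy-7-oxohept-5-en-2-yl]-2-hydroxy-5-methoxyphenyl}-2-oxoethyl)triphenylphosphonium bromide | O=C(C[P+](c1ccccc1)(c1ccccc1)c1ccccc1)c1cc(OC)cc([C@H](C)CC/C=C/C(=O)OCC)c1O.[Br-]
F8 | step 5 | ethyl (2E,6R)-6-{2-hydroxy-5-methoxy-3-[(triphenyl-λ5-phosphanylidene)acetyl]phenyl}hept-2-enoate | O=C(C=P(c1ccccc1)(c1ccccc1)c1ccccc1)c1cc(OC)cc([C@H](C)CC/C=C/C(=O)OCC)c1O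
F9 | step 5 | ethyl (2E,4E,6E)-8-{3-[(2R,5E)-7-ethoxy-7-oxohept-5-en-2-yl]-2-hydroxy-5-methoxyphenyl}-8-oxoocta-2,4,6-trienoate | CCOC(=O)/C=C/C=C/C=C/C(=O)c1cc(OC)cc([C@H](C)CC/C=C/C(=O)OCC)c1O
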